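Whatever substrate is still in the flask at the end is a leftover to be recovered, so we ask when the leftover stops being what there is most of.

    substrate → single ring (k1 = 0.0182 h⁻¹)
    2 substrate → open dimer (k2 = 0.0229 M⁻¹ h⁻¹)
    substrate + open dimer → open trimer (k3 = 0.0537 M⁻¹ h⁻¹)
    open dimer → ring dimer (k4 = 0.0271 h⁻¹)
    crystals ⇌ single ring, rate k5*(cs5 - [single ring]) while solid is left; crystals form when [single ring] > cs5 (cs5 = 0.19 M, k5 = 5.81 h⁻¹)
    single ring ⇌ isomer of the product (K6 = 0.811, k6 = 0.0715 h⁻¹)

all flasks: substrate 0.32 M
- summer: time 15 h
- noon: time 30 h
- dawn: time 60 h

* which of these there is most of at the end, counted by the substrate in it, summer (isomer of the product / single ring / open dimer / substrate / ring dimer)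
* which of these there is most of at the end, counted by the substrate in it, noon (isomer of the product / single ring / open dimer / substrate / ring dimer)
* which of these there is most of at the end, counted by the substrate in it, dawn (isomer of the product / single ring / open dimer / substrate / ring dimer)
* the largest of these amounts at the end, in percent of the substrate charged, summer
* the largest of these amounts at the end, in percent of the substrate charged, noon
* the largest of these amounts at the end, in percent of the substrate charged, dawn

- percent here means substrate units held: one open dimer or ring dimer counts as two
- percent here means substrate units held: one open trimer counts as three
- what is said of single ring includes crystals
- for a step with 2 of a species take k times the square, and two of it per event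
- crystals is a solid; its amount is given per volume of the solution
- run time (summer): 15 h

Turn the question round: for the leftover to lose to single ring, single ring must hold a larger fraction of the charge than substrate does. At the charge, the dimer route uses 0.805 of substrate for each unit the ring route uses; call this the pull. We set step 3 aside. Let E be the decay factor of the ring route over the time, and D be one plus the pull times what E lacks of one. Substrate left is then E over D, and the ring pool, single ring with isomer of the product, is the natural log of D over the pull. At dawn that gives 0.219 substrate and 0.532 pool. Even the whole dawn pool stands below the solubility, at 0.170 M against 0.19 M, so we count no crystals. Because step 6 relaxes in 6.26 h, far shorter than the 60 h of dawn, we give single ring its equilibrium share of the pool, 0.552.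

The dawn flask then has a lead of 0.744, the fraction held as substrate over the fraction held as single ring. The even flask, with a lead of one, is the zero of our scale, and dawn stands a quarter below it. Giving the whole rest to either dimer as a test, we commit to single ring at 29.4% for dawn. Summer goes to substrate at 63.8%, and noon to substrate at 43.3%.

The forecast says substrate at 63.3% in summer, substrate at 42.2% at noon and single ring at 29.9% at dawn, taking “single ring is about 55% of that pool plus a small lag term”. Our dawn figure for single ring is lower than the forecast's.

The flask gives substrate at 63.3% in summer, substrate at 42.4% at noon and single ring at 30.2% at dawn. Substrate and single ring stand level at 47.8 h, and the dawn answer changes for a reading earlier than that. Our reckoned lead goes from 0.744 at dawn to 1.43 for the same charge read at 40 h, which is more than even, and that neighbour held 33.2% as substrate against 25.6% as single ring.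

The numbers of this flask were chosen freely; what happens was integrated by code.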